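**Retrosynthetic overview**

1. The last bond made is the ester C–O bond between caffeic acid and the primary alcohol of (2R,3S,4S)-lariciresinol (Mitsunobu reaction).
2. The strategy rests on oxolane atoms C3 and C4, which carry two cis one-carbon arms of different oxidation level (C3–CH2O and C4–CH2Ar). These are the two carbons of a ketene stapled across a C3=C4 alkene. Dichloroketene adds [2+2] to an (R)-2-aryl-2,5-dihydrofuran anti to the C2 aryl group, and methoxide then cuts the C(=O)–CCl2 bond of the cyclobutanone.
3. On the C4 arm, CHCl2 becomes an aldehyde held as a cis-fused lactol, which takes an aryl Grignard reagent; the benzylic OH is then hydrogenolysed. On the C3 arm, the ester is reduced to CH2OH.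
4. The dihydrofuran comes from vanillin by vinyl Grignard addition, Sharpless kinetic resolution (sets C2), O-allylation and ring-closing metathesis.
5. Ring order: oxolane (metathesis), cyclobutanone ([2+2], then opened), lactol ring (closed, then opened). The phenol of ring A travels as a tosylate so that the benzylic, allylic C2–O bond stays electron-poor.

Key step: step 6

Remark: Ts = 4-methylbenzenesulfonyl; ring A = aryl group on C2; ring B = aryl group of the benzyl arm on C4; oxolane numbering O1, C2 (aryl), C3 (CH2O arm), C4 (benzyl arm), C5.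

**Route**

Step 1
Reactants: 1 vanillin
Product: 2 4-formyl-2-methoxyphenyl 4-methylbenzenesulfonate
Conditions: TsCl, Et3N, DMAP (cat.), CH2Cl2, 0 °C → rt
Reagents that add atoms: 4-methylbenzenesulfonyl chloride, Cc1ccc(cc1)S(=O)(=O)Cl
Why: Sulfonylation of the phenol under amine base with DMAP catalysis is fast and leaves the aldehyde alone; the tosylate is chosen over an ether because it makes ring A electron-poor, which should keep the later benzylic C2–O bond from ionizing under Lewis acid and from being cut in the hydrogenolysis of step 12.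

Step 2
Reactants: 2 aldehyde tosylate; 3 vinylmagnesium bromide
Product: 4 rac-4-(1-hydroxyprop-2-enyl)-2-methoxyphenyl 4-methylbenzenesulfonate
Conditions: THF, −78 °C; aq. NH4Cl
Reagents that add atoms: none
Why: 1,2-Addition of a vinyl Grignard reagent to the aryl aldehyde at −78 °C, where an aryl sulfonate is inert, should give the allylic alcohol as a racemate.

Step 3
Reactants: 4 racemic allylic alcohol
Product: 5 4-[(1R)-1-hydroxyprop-2-enyl]-2-methoxyphenyl 4-methylbenzenesulfonate
Conditions: Ti(OiPr)4 (0.1 equiv), D-(−)-DIPT (0.15 equiv), t-BuOOH (0.6 equiv), 4 Å MS, CH2Cl2, −20 °C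
Reagents that add atoms: none
Why: Sharpless kinetic resolution: with D-(−)-DIPT the titanium tartrate epoxidizes the (S)-alcohol much faster, so running to a little beyond half conversion should leave the (R)-alcohol, which carries the future C2 of the oxolane, in high enantiomeric purity (reagent control).

Step 4
Reactants: 5 (R)-allylic alcohol; 6 allyl bromide
Product: 7 2-methoxy-4-[(1R)-1-(prop-2-enyloxy)prop-2-enyl]phenyl 4-methylbenzenesulfonate
Conditions: NaH, Bu4NI (cat.), THF, 0 °C → rt
Reagents that add atoms: none
Why: Williamson etherification of the sodium alkoxide with allyl bromide is an SN2 reaction at the allyl carbon and does not touch the carbinol stereocentre.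

Step 5
Reactants: 7 (R)-diene ether
Product: 8 4-[(2R)-2,5-dihydrofuran-2-yl]-2-methoxyphenyl 4-methylbenzenesulfonate
Conditions: second-generation Grubbs catalyst RuCl2(=CHPh)(PCy3)(H2IMes) (2 mol%), CH2Cl2, 40 °C
Reagents that add atoms: none
Why: Ring-closing metathesis of the 1,6-diene to the five-membered 2,5-dihydrofuran is driven by loss of ethylene and leaves C2 untouched.

Step 6
Reactants: 8 (R)-2-aryl-2,5-dihydrofuran; 9 trichloroacetyl chloride
Product: 11 (1S,4R,5R)-7,7-dichloro-4-[3-methoxy-4-(tosyloxy)phenyl]-3-oxabicyclo[3.2.0]heptan-6-one, via dichloroketene 10 (not isolated)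
Conditions: Cl3CCOCl (slow addition), Zn–Cu couple, POCl3, Et2O, 20–35 °C
Reagents that add atoms: none
Why: Dichloroketene 10, freed from 9 by zinc, adds to the C3=C4 alkene of 8 in a concerted, asynchronous [2+2] cycloaddition in which the bond from the ketene carbonyl carbon leads; the closest known reaction type is the dichloroketene addition to cyclopentene, cyclohexene and 2,5-dihydrofuran itself under zinc/POCl3 conditions. The cyclobutanone ring closes in this single intermolecular cycloaddition (C3–C(=O) and C4–CCl2 form together) and can only be cis-fused to the five-membered ring. The new stereocentres C3 and C4 are therefore set cis to each other by the suprafacial addition, and their sense relative to C2 is set by the aryl group, which shields its own face so that the ketene arrives anti to it. The orientation needed (carbonyl carbon on C3, CCl2 on C4) rests on the same group: positive charge builds up on the alkene carbon that bonds second, C4 next to C5H2 carries it better than C3 next to the inductively withdrawing aryl-bearing C2, and the bulky CCl2 end stays away from the substituted side. The sulfonate keeps ring A electron-poor, so the benzylic, allylic C2–O bond should resist ZnCl2 and acylation by the acid chloride, and POCl3 ties up the ZnCl2.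

Step 7
Reactants: 11 dichlorocyclobutanone
Product: 12 methyl (2R,3R,4S)-4-(dichloromethyl)-2-[3-methoxy-4-(tosyloxy)phenyl]oxolane-3-carboxylate
Conditions: NaOMe (0.2 equiv), MeOH–THF, −20 °C → 0 °C; AcOH
Reagents that add atoms: methanol, CO
Why: Haloform-type cleavage: methoxide adds to the strained carbonyl, the tetrahedral intermediate expels the carbanion stabilized by two chlorines and methanol protonates it, so C3 keeps the ester and C4 the CHCl2 group on the same face; substoichiometric base at low temperature should avoid epimerization at C3, β-elimination of the ring oxygen and loss of the aryl sulfonate.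

Step 8
Reactants: 12 dichloromethyl ester
Product: 13 {(2R,3S,4S)-4-(dichloromethyl)-2-[3-methoxy-4-(tosyloxy)phenyl]oxolan-3-yl}methanol
Conditions: iBu2AlH (2.5 equiv), CH2Cl2, −78 °C → −40 °C; aq. potassium sodium tartrate (KNaC4H4O6)
Reagents that add atoms: none
Why: Hydride reduction of the ester to the primary alcohol with iBu2AlH at low temperature leaves the alkyl gem-dichloride and the aryl sulfonate alone.

Step 9
Reactants: 13 dichloromethyl alcohol
Product: 14 (1S,5S,6R)-6-[3-methoxy-4-(tosyloxy)phenyl]-3,7-dioxabicyclo[3.3.0]octan-2-ol (both anomers)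
Conditions: AgNO3 (2.5 equiv), 2,6-lutidine, THF–H2O, 50 °C
Reagents that add atoms: water, O
Why: Silver-assisted hydrolysis of the geminal dichloride with neighbouring-group participation: the cis CH2OH displaces the first chloride in a 5-exo-tet closure, the α-chloro ether so formed ionizes at once and water adds, which should give the aldehyde directly as the cis-fused lactol in which C4 cannot epimerize.

Step 10
Reactants: 15 4-bromo-2-methoxyphenol
Product: 16 1-(benzyloxy)-4-bromo-2-methoxybenzene
Conditions: BnBr, K2CO3, DMF, rt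
Reagents that add atoms: benzyl bromide, BrCc1ccccc1
Why: Williamson benzylation of the phenoxide is routine and gives an ether that survives Grignard formation.

Step 11
Reactants: 14 lactol; 16 aryl bromide
Product: 18 4-[(2R,3S,4S)-4-{[4-(benzyloxy)-3-methoxyphenyl](hydroxy)methyl}-3-(hydroxymethyl)oxolan-2-yl]-2-methoxyphenyl 4-methylbenzenesulfonate (both carbinol epimers), via aryl Grignard reagent 17 (not isolated)
Conditions: Mg, I2 (cat.), THF, 50 °C (17, 3 equiv); then 14, THF, 0 °C; aq. NH4Cl
Reagents that add atoms: none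
Why: Grignard addition to a lactol: the first equivalent deprotonates the hemiacetal and opens it to the alkoxy aldehyde, the second adds to the aldehyde faster than C4 can enolize; the configuration of the new carbinol does not matter because step 12 removes it.

Step 12
Reactants: 18 diol
Product: 19 4-[(2R,3S,4S)-4-(4-hydroxy-3-methoxybenzyl)-3-(hydroxymethyl)oxolan-2-yl]-2-methoxyphenyl 4-methylbenzenesulfonate
Conditions: H2 (1 atm), Pd(OH)2/C, EtOH–AcOH, rt
Reagents that add atoms: none
Why: Catalytic hydrogenolysis should cleave the benzyl ether and then the benzylic C–OH bond para to the freed phenol (if acid first closes the diol to the furofuran, the same C–O bond is cut to the same product), while the ring C2–O bond stays because its arene is deactivated by the sulfonate; C2, C3 and C4 are not involved.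

Step 13
Reactants: 19 monotosylate
Product: 20 (2R,3S,4S)-lariciresinol, 4-[(2R,3S,4S)-4-(4-hydroxy-3-methoxybenzyl)-3-(hydroxymethyl)oxolan-2-yl]-2-methoxyphenol
Conditions: KOH, MeOH–H2O, 65 °C; then aq. HCl to pH 4
Reagents that add atoms: none
Why: Alkaline cleavage of the aryl sulfonate (hydroxide attacks sulfur, phenoxide leaves) should proceed cleanly because the triol has no other base-labile group and no acidic C–H at its stereocentres.

Step 14
Reactants: 20 (2R,3S,4S)-lariciresinol; 21 caffeic acid
Product: 22 [(2R,3S,4S)-2-(4-hydroxy-3-methoxyphenyl)-4-(4-hydroxy-3-methoxybenzyl)oxolan-3-yl]methyl (2E)-3-(3,4-dihydroxyphenyl)prop-2-enoate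
Conditions: PPh3, DIAD, THF, 0 °C → rt
Reagents that add atoms: none
Why: Mitsunobu esterification: only the carboxylic acid is acidic enough to protonate the PPh3–DIAD betaine and the primary alcohol is the only aliphatic hydroxyl, so the ester should form chemoselectively beside four free phenols, at a CH2 carbon without stereochemical consequence and without touching the E alkene.

**Compound list**

1 | vanillin (4-hydroxy-3-methoxybenzaldehyde) | COc1cc(C=O)ccc1O | starting material
2 | 4-formyl-2-methoxyphenyl 4-methylbenzenesulfonate | COc1cc(C=O)ccc1OS(=O)(=O)c1ccc(C)cc1 | intermediate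
3 | vinylmagnesium bromide | C=C[Mg]Br | starting material
4 | rac-4-(1-hydroxyprop-2-enyl)-2-methoxyphenyl 4-methylbenzenesulfonate | COc1cc(C(O)C=C)ccc1OS(=O)(=O)c1ccc(C)cc1 | intermediate
5 | 4-[(1R)-1-hydroxyprop-2-enyl]-2-methoxyphenyl 4-methylbenzenesulfonate | COc1cc([C@H](O)C=C)ccc1OS(=O)(=O)c1ccc(C)cc1 | intermediate
6 | allyl bromide | C=CCBr | starting material
7 | 2-methoxy-4-[(1R)-1-(prop-2-enyloxy)prop-2-enyl]phenyl 4-methylbenzenesulfonate | COc1cc([C@H](OCC=C)C=C)ccc1OS(=O)(=O)c1ccc(C)cc1 | intermediate
8 | 4-[(2R)-2,5-dihydrofuran-2-yl]-2-methoxyphenyl 4-methylbenzenesulfonate | COc1cc([C@@H]2OCC=C2)ccc1OS(=O)(=O)c1ccc(C)cc1 | intermediate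
9 | trichloroacetyl chloride | ClC(Cl)(Cl)C(=O)Cl | starting material
10 | dichloroketene | ClC(Cl)=C=O | intermediate
11 | (1S,4R,5R)-7,7-dichloro-4-[3-methoxy-4-(tosyloxy)phenyl]-3-oxabicyclo[3.2.0]heptan-6-one (cis-fused, aryl anti to the four-membered ring, C=O on the bridgehead next to the aryl-bearing carbon) | ClC1(Cl)[C@@H]2CO[C@@H](c3ccc(OS(=O)(=O)c4ccc(C)cc4)c(OC)c3)[C@@H]2C1=O | intermediate
12 | methyl (2R,3R,4S)-4-(dichloromethyl)-2-[3-methoxy-4-(tosyloxy)phenyl]oxolane-3-carboxylate | ClC(Cl)[C@@H]1CO[C@@H](c2ccc(OS(=O)(=O)c3ccc(C)cc3)c(OC)c2)[C@@H]1C(=O)OC | intermediate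
13 | {(2R,3S,4S)-4-(dichloromethyl)-2-[3-methoxy-4-(tosyloxy)phenyl]oxolan-3-yl}methanol | ClC(Cl)[C@@H]1CO[C@@H](c2ccc(OS(=O)(=O)c3ccc(C)cc3)c(OC)c2)[C@@H]1CO | intermediate
14 | (1S,5S,6R)-6-[3-methoxy-4-(tosyloxy)phenyl]-3,7-dioxabicyclo[3.3.0]octan-2-ol (cis-fused lactol, aryl exo, both anomers) | OC1[C@@H]2CO[C@@H](c3ccc(OS(=O)(=O)c4ccc(C)cc4)c(OC)c3)[C@@H]2CO1 | intermediate
15 | 4-bromo-2-methoxyphenol | COc1cc(Br)ccc1O | starting material
16 | 1-(benzyloxy)-4-bromo-2-methoxybenzene | COc1cc(Br)ccc1OCc1ccccc1 | intermediate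
17 | [4-(benzyloxy)-3-methoxyphenyl]magnesium bromide | COc1cc([Mg]Br)ccc1OCc1ccccc1 | intermediate
18 | 4-[(2R,3S,4S)-4-{[4-(benzyloxy)-3-methoxyphenyl](hydroxy)methyl}-3-(hydroxymethyl)oxolan-2-yl]-2-methoxyphenyl 4-methylbenzenesulfonate (both carbinol epimers) | COc1cc(C(O)[C@@H]2CO[C@@H](c3ccc(OS(=O)(=O)c4ccc(C)cc4)c(OC)c3)[C@@H]2CO)ccc1OCc1ccccc1 | intermediate
19 | 4-[(2R,3S,4S)-4-(4-hydroxy-3-methoxybenzyl)-3-(hydroxymethyl)oxolan-2-yl]-2-methoxyphenyl 4-methylbenzenesulfonate | COc1cc(C[C@@H]2CO[C@@H](c3ccc(OS(=O)(=O)c4ccc(C)cc4)c(OC)c3)[C@@H]2CO)ccc1O | intermediate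
20 | (2R,3S,4S)-lariciresinol, 4-[(2R,3S,4S)-4-(4-hydroxy-3-methoxybenzyl)-3-(hydroxymethyl)oxolan-2-yl]-2-methoxyphenol | COc1cc(C[C@@H]2CO[C@@H](c3ccc(O)c(OC)c3)[C@@H]2CO)ccc1O | intermediate
21 | caffeic acid | O=C(O)/C=C/c1ccc(O)c(O)c1 | starting material
22 | [(2R,3S,4S)-2-(4-hydroxy-3-methoxyphenyl)-4-(4-hydroxy-3-methoxybenzyl)oxolan-3-yl]methyl (2E)-3-(3,4-dihydroxyphenyl)prop-2-enoate (CNP0132883.1) | COc1cc(C[C@@H]2CO[C@@H](c3ccc(O)c(OC)c3)[C@@H]2COC(=O)/C=C/c2ccc(O)c(O)c2)ccc1O | target

**Step count and risks**

Total step count: 14. Longest linear sequence: 13 steps (steps 1–9 and 11–14; step 10 is a side branch).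

Steps most likely to fail:

1. Step 6. The alkene is deactivated by two allylic C–O bonds, so it may react so slowly that the ketene acylates the ring oxygen (zwitterion, then C2–O cleavage) or oligomerizes, and the orientation of addition across C3=C4 may be poor. The fallback sets out from 5 and comes back at 19; it forms the C3–C4 bond by a radical cyclization instead of stapling it. Alcohol 5 is epoxidized under Sharpless conditions with L-(+)-DIPT, for which it is the fast-reacting enantiomer (Ti(OiPr)4, t-BuOOH, CH2Cl2, −20 °C), to the erythro epoxy alcohol F1. Commercial coniferyl alcohol is benzylated at the phenol (BnBr, K2CO3, acetone) to 4-O-benzylconiferyl alcohol F2, and PBr3 in Et2O at 0 °C turns it into the cinnamyl bromide F3. The sodium alkoxide of F1 (NaH, THF, 0 °C) is alkylated with F3 to the epoxy ether F4. Cp2TiCl, made from Cp2TiCl2 and zinc dust in THF, is a trivalent titanium reagent that opens the terminal epoxide homolytically to the secondary radical at the future C3. This radical should close 5-exo-trig onto the cinnamyl alkene through a chair-like transition state (aryl pseudo-equatorial gives 2,3-trans; the substituted radical carbon gives 3,4-cis), and the benzylic radical is reduced and protonated to the oxolane alcohol F5. Hydrogenolysis of the benzyl ether (H2, Pd/C, EtOAc) then gives 19.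

2. Step 9. The unactivated dichloromethyl group may ionize too slowly, or the hydroxy aldehyde may epimerize at C4 before it closes to the lactol. The fallback sets out from 12 and comes back at 19; the CHCl2 carbon is not raised to the aldehyde but coupled directly. Bu3SnH (1.05 equiv) with AIBN in benzene at 80 °C should remove one chlorine only, because the α-chloroalkyl radical forms far faster than a primary alkyl radical, and give the chloromethyl ester F6. An iron-catalysed Kumada-type coupling of this primary alkyl chloride with aryl Grignard reagent 17 (FeCl3, TMEDA, THF, slow addition, 0–40 °C) forms the C–aryl bond of the benzyl arm and gives the ester F7. Hydrogenolysis (H2, Pd/C) frees the ring B phenol to give the ester F8, and iBu2AlH reduces its ester to 19.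

3. Step 14. A phenol may be O-alkylated by the alkoxyphosphonium ion, the betaine may be quenched by the four phenols, and the triol–acid pair may be poorly soluble. The fallback sets out from 20 and comes back at 22; it makes the cinnamate double bond last. Heating 20 with Meldrum's acid in toluene at 90 °C should open the dioxanedione with the primary alcohol, the best nucleophile present, and give the malonic half ester F9. A Knoevenagel–Doebner condensation of F9 with commercial 3,4-dihydroxybenzaldehyde (pyridine, piperidine cat., 50 °C) with decarboxylation gives the E-caffeate 22.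

**Further compounds**

F1 | step 6 | (S)-[3-methoxy-4-(tosyloxy)phenyl][(2R)-oxiran-2-yl]methanol (erythro epoxy alcohol from 5) | COc1cc([C@H](O)[C@H]2CO2)ccc1OS(=O)(=O)c1ccc(C)cc1
F2 | step 6 | (2E)-3-[4-(benzyloxy)-3-methoxyphenyl]prop-2-en-1-ol (4-O-benzylconiferyl alcohol) | COc1cc(/C=C/CO)ccc1OCc1ccccc1
F3 | step 6 | 1-(benzyloxy)-4-[(1E)-3-bromoprop-1-enyl]-2-methoxybenzene | COc1cc(/C=C/CBr)ccc1OCc1ccccc1
F4 | step 6 | (2E)-3-[4-(benzyloxy)-3-methoxyphenyl]prop-2-enyl ether of F1 (epoxy ether) | COc1cc([C@H](OC/C=C/c2ccc(OCc3ccccc3)c(OC)c2)[C@H]2CO2)ccc1OS(=O)(=O)c1ccc(C)cc1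
F5 | step 6 | 4-[(2R,3S,4S)-4-[4-(benzyloxy)-3-methoxybenzyl]-3-(hydroxymethyl)oxolan-2-yl]-2-methoxyphenyl 4-methylbenzenesulfonate | COc1cc(C[C@@H]2CO[C@@H](c3ccc(OS(=O)(=O)c4ccc(C)cc4)c(OC)c3)[C@@H]2CO)ccc1OCc1ccccc1
F6 | step 9 | methyl (2R,3R,4S)-4-(chloromethyl)-2-[3-methoxy-4-(tosyloxy)phenyl]oxolane-3-carboxylate | ClC[C@@H]1CO[C@@H](c2ccc(OS(=O)(=O)c3ccc(C)cc3)c(OC)c2)[C@@H]1C(=O)OC
F7 | step 9 | methyl (2R,3R,4S)-4-[4-(benzyloxy)-3-methoxybenzyl]-2-[3-methoxy-4-(tosyloxy)phenyl]oxolane-3-carboxylate | COc1cc(C[C@@H]2CO[C@@H](c3ccc(OS(=O)(=O)c4ccc(C)cc4)c(OC)c3)[C@@H]2C(=O)OC)ccc1OCc1ccccc1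
F8 | step 9 | methyl (2R,3R,4S)-4-(4-hydroxy-3-methoxybenzyl)-2-[3-methoxy-4-(tosyloxy)phenyl]oxolane-3-carboxylate | COc1cc(C[C@@H]2CO[C@@H](c3ccc(OS(=O)(=O)c4ccc(C)cc4)c(OC)c3)[C@@H]2C(=O)OC)ccc1O
F9 | step 14 | 3-{[(2R,3S,4S)-2-(4-hydroxy-3-methoxyphenyl)-4-(4-hydroxy-3-methoxybenzyl)oxolan-3-yl]methoxy}-3-oxopropanoic acid | COc1cc(C[C@@H]2CO[C@@H](c3ccc(O)c(OC)c3)[C@@H]2COC(=O)CC(=O)O)ccc1O
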